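The data stem from a simulated flask with constants of no real substance, and the scatter is random.

At early times in the north-west run, which is the asked flask itself followed so far, substrate is down to 15.4% at 0.167 h and side product stands at 6.2%. So 78.4% of the substrate charged sits in forms you do not read.

| flask | substrate | reagent | remark | time |
|---|---|---|---|---|
| north-west | 0.25 M | 0.25 M (in portions, 4) | the very flask that is asked about, followed so far; portions every 1.0 min |  |
| south-west | 0.17 M | 0.25 M (in portions, 4) | run made earlier; portions every 1.0 min |  |
| flask | 0.25 M | 0.250 M (in portions, 4) | the portions of reagent follow each other after 1.0 min, the first at the start | 8.0 h |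

| run | time / h | substrate / % | side product / % |
|---|---|---|---|
| north-west | 0.167 | 15.4 | 6.2 |
| north-west | 0.500 | 10.7 | 24.0 |
| north-west | 0.833 | 9.7 | 34.7 |
| north-west | 1.33 | 10.0 | 40.0 |
| north-west | 2.00 | 9.6 | 42.2 |
| north-west | 2.50 | 9.4 | 42.7 |
| north-west | 3.00 | 9.5 | 43.5 |
| south-west | 0.333 | 8.2 | 15.1 |
| south-west | 0.833 | 5.8 | 38.7 |
| south-west | 1.50 | 3.8 | 54.5 |
| south-west | 2.50 | 2.1 | 63.9 |
| south-west | 3.00 | 1.4 | 66.5 |
| south-west | 4.00 | 1.7 | 70.0 |
| south-west | 6.00 | 1.2 | 73.4 |

(readings scatter by 0.3 percentage points)

- percentages count the substrate that a species holds: one side product counts as two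
- what has gone from substrate into another species counts as reacted, even if it can come back

1. conversion of substrate at 8.0 h
2. amount of side product at 8.0 h, in percent of the substrate charged

Why does substrate in the north-west run stay near 9.5% while the south-west run reaches 1.2%? The south-west run has 1.47 reagent per substrate against 1.00, so I read reagent as the limiting reagent. Taking the last readings and assuming no reagent remains, the north-west run gives 1.10 and the south-west run 1.49. I call this ratio, reagent charged per substrate reacted, the reagent price. The dearer south-west run holds more side product at its last reading, 73.4% at 6.00 h, than the north-west run at its own, 43.5% at 3.00 h.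

Does time still matter in the north-west run? Substrate moved 0.1 percentage points between 2.00 h and 3.00 h, with a reading scatter of 0.3 points. Side product moved 1.3 points over the same interval, so my reckoning is a conversion of 90.5% and, less firmly, side product near 43.5%. The forecast gives 90.7% and a higher 45%, noting: “Why it stalls is not clear, so its tail is uncertain.”

The flask gives 90.7% and 43.3%, so the forecast holds within its margin.

    substrate + reagent → mono adduct (k = 1.10 M⁻¹ min⁻¹)
    substrate ⇌ dormant form (K = 2.10, k = 0.150 min⁻¹)
    substrate + tris adduct → side product (k = 1.40 M⁻¹ min⁻¹)
    reagent + mono adduct → bis adduct (k = 1.00 M⁻¹ min⁻¹)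
    reagent + bis adduct → tris adduct (k = 3.10 M⁻¹ min⁻¹)

Reagent stands at 0% at 8.00 h, so the price of this flask is 1.10.

A neighbour charged with 0.42 M of reagent has, at that price, enough for 152% of its substrate, so you expect full conversion and, if its reagent is used up too, a price rising to 1.68. It gives a conversion of >99.9%, with 0% of its reagent left and 71.1% side product.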